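**Retrosynthetic overview**
1. Macrocarpal H comes from Vilsmeier diformylation and Wittig methylenation of a C4 ketone, on a 1β-(ArCH–iBu) decalone. The isobutyl group arises by hydrogenating a prenyl unit installed by Friedel–Crafts allylation of phloroglucinol with a tertiary allylic alcohol.
2. That allylic alcohol is made from an (E)-enoate on a trans-decalone, and the decalone comes from one intramolecular Diels–Alder (IMDA). A 2-silyloxydiene (from a vinyl ketone) adds to the γ,δ-alkene of a dienoate. This single step closes ring B (as the tether ring) and ring A together and sets C10 (quaternary), C5 and C1.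
3. The IMDA substrate comes from (R)-α-terpineol. Ozonolysis opens its ring (terpineol C1=C2 corresponds to C10/C5). The aldehyde is homologated to a vinyl ketone, and the methyl ketone is converted by HWE to the dienoate. C7 is the only stereochemical input.

Assumption: (R)-(+)-α-terpineol is available in ≥95% ee. Minor diastereomers from Step 4 (alkene geometry), Step 8 (C10/C5/C1) and Step 11 (benzylic carbon) are separated chromatographically.

**Step 1**
Reactants: 1 (R)-α-terpineol
Product: 2 TBS ether of 1
Conditions: TBSOTf, 2,6-lutidine, CH2Cl2, 0 °C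
Reagents that add atoms: TBSOTf, CC(C)(C)[Si](C)(C)OS(=O)(=O)C(F)(F)F
Why: Silylation of the tertiary alcohol stops it closing onto the aldehyde formed later; no stereocentre is touched.

**Step 2**
Reactants: 2
Product: 3 keto-aldehyde
Conditions: O3, CH2Cl2/MeOH, –78 °C; then PPh3
Reagents that add atoms: ozone, [O-][O+]=O
Why: Ozonolysis cleaves the only alkene, opening the terpineol ring and retaining C7 as the sole stereocentre.

**Step 3**
Reactants: 3
Product: 4 methyl enol ether
Conditions: [Ph3PCH2OMe]Cl, KOtBu, THF, –78 → 0 °C (1 equiv ylide)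
Reagents that add atoms: methoxymethylene ylide, COC=P(c1ccccc1)(c1ccccc1)c1ccccc1
Why: Wittig homologation of the aldehyde is much faster than attack on the methyl ketone, and the enol ether masks the future C4 aldehyde; no new stereocentre.

**Step 4**
Reactants: 4; 5 triethyl 4-phosphonocrotonate
Product: 6 dienoate
Conditions: NaH, THF, 0 → 65 °C
Reagents that add atoms: none
Why: Horner–Wadsworth–Emmons olefination of the methyl ketone gives the (E)-C10=C1 alkene, with the dienoate chain cis to the C14 methyl; this geometry later fixes C1 cis to C10–CH3, and the Z isomer is removed by chromatography.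

**Step 5**
Reactants: 6
Product: 7 aldehyde
Conditions: 1 M HCl, THF, 25 °C
Reagents that add atoms: water, O
Why: Enol ether hydrolysis unmasks the C4 aldehyde (the old aldehyde carbon becomes C5H2); the TBS ether and dienoate survive.

**Step 6**
Reactants: 7
Product: 8 allylic alcohol
Conditions: CH2=CHMgBr, THF, –78 °C
Reagents that add atoms: vinylmagnesium bromide, C=C[Mg]Br
Why: 1,2-Grignard addition is chemoselective for the aldehyde over the ester at –78 °C and adds C3 and C2; the carbinol centre is temporary.

**Step 7**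
Reactants: 8
Product: 9 vinyl ketone (used crude)
Conditions: Dess–Martin periodinane, NaHCO3, CH2Cl2, 0 °C
Reagents that add atoms: none
Why: Oxidation of the allylic alcohol gives the C4 ketone and erases the temporary stereocentre.

**Step 8**
Reactants: 9
Product: 11 trans-decalin silyl enol ether, via the transient 10 (2-silyloxydiene)
Conditions: TBSOTf, Et3N, CH2Cl2, 0 °C; then PhMe, BHT, 110 °C
Reagents that add atoms: TBSOTf, CC(C)(C)[Si](C)(C)OS(=O)(=O)C(F)(F)F
Why: Soft enolisation gives the (Z)-2-silyloxydiene 10, whose nucleophilic C5 terminus adds to C10, the δ-carbon of the dienoate, in an intramolecular Diels–Alder with matched polarity. The exo, chair-like tether transition state, with the bulky C11 group equatorial, gives trans fusion and sets the C10 quaternary centre relative to C7. Suprafacial addition to the E-alkene puts the C1 chain cis to the C10 methyl.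

**Step 9**
Reactants: 11
Product: 12 tertiary allylic alcohol
Conditions: MeMgBr (3 equiv), CeCl3, THF, 0 °C
Reagents that add atoms: methylmagnesium bromide, C[Mg]Br
Why: Double 1,2-addition to the ester converts CO2Et into C(CH3)2OH, which becomes the isobutyl CH(CH3)2; the silyl enol ether and TBS ether are inert and no stereocentre changes.

**Step 10**
Reactants: 12
Product: 13 trans-decalone
Conditions: TBAF·3H2O, THF, 25 °C
Reagents that add atoms: none
Why: Fluoride cleaves the silyl enol ether to the C4 ketone, and enolate equilibration converts C5 (α to the ketone) to the stable trans-fused 5α-H; the hindered tertiary C11 TBS ether survives.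

**Step 11**
Reactants: 13; 14 phloroglucinol (4 equiv)
Product: 15 prenyl-phloroglucinol
Conditions: Sc(OTf)3 (10 mol %), MeNO2, 25 °C
Reagents that add atoms: none
Why: Friedel–Crafts allylation: ionisation of the tertiary allylic alcohol gives an allyl cation that phloroglucinol attacks at the less hindered secondary terminus, from the face opposite the C10 quaternary centre. The benzylic centre is thus set by 1,2-induction from C1.

**Step 12**
Reactants: 15
Product: 16 isobutyl compound
Conditions: H2 (1 atm), 10% Pd/C, EtOAc, 25 °C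
Reagents that add atoms: none (hydrogen only)
Why: Hydrogenation reduces the trisubstituted prenyl C=C to isobutyl while the ketone, arene and TBS ether are untouched; the benzylic centre is not allylic and is unaffected.

**Step 13**
Reactants: 16
Product: 17 4(15)-ene
Conditions: Ph3PCH3Br (6 equiv), KOtBu (6 equiv), THF, 0 → 65 °C
Reagents that add atoms: methylenetriphenylphosphorane, C=P(c1ccccc1)(c1ccccc1)c1ccccc1
Why: Wittig methylenation of the C4 ketone gives the exocyclic alkene; excess ylide first converts the three phenols to phenoxides, which are inert to it.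

**Step 14**
Reactants: 17
Product: 18 O-TBS macrocarpal H
Conditions: POCl3, DMF, 0 → 25 °C; then aq. NaOAc
Reagents that add atoms: DMF, CN(C)C=O; water, O
Why: Vilsmeier–Haack double formylation of the 5-alkylphloroglucinol occurs at the two ring positions each flanked by OH groups.

**Step 15**
Reactants: 18
Product: 19 macrocarpal H
Conditions: HF·pyridine, THF, 0 → 25 °C
Reagents that add atoms: none
Why: Fluoride removes the tertiary TBS ether to give the free 11-OH; nothing else changes.

**Compound list**

| No. | Name | SMILES | Role |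
|---|---|---|---|
| 1 | (R)-(+)-α-terpineol | CC1=CC[C@H](C(C)(C)O)CC1 | starting material |
| 2 | TBS ether of (R)-α-terpineol | CC1=CC[C@H](C(C)(C)O[Si](C)(C)C(C)(C)C)CC1 | intermediate |
| 3 | (3R)-3-{2-[(TBS)oxy]propan-2-yl}-6-oxoheptanal | CC(=O)CC[C@H](CC=O)C(C)(C)O[Si](C)(C)C(C)(C)C | intermediate |
| 4 | (5R)-5-{2-[(TBS)oxy]propan-2-yl}-8-methoxyoct-7-en-2-one (E/Z) | CC(=O)CC[C@H](CC=COC)C(C)(C)O[Si](C)(C)C(C)(C)C | intermediate |
| 5 | ethyl (2E)-4-(diethoxyphosphoryl)but-2-enoate | CCOC(=O)/C=C/CP(=O)(OCC)OCC | starting material |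
| 6 | ethyl (2E,4E,8R)-8-{2-[(TBS)oxy]propan-2-yl}-11-methoxy-5-methylundeca-2,4,10-trienoate | CCOC(=O)/C=C/C=C(\C)CC[C@H](CC=COC)C(C)(C)O[Si](C)(C)C(C)(C)C | intermediate |
| 7 | ethyl (2E,4E,8R)-8-{2-[(TBS)oxy]propan-2-yl}-5-methyl-11-oxoundeca-2,4-dienoate | CCOC(=O)/C=C/C=C(\C)CC[C@H](CCC=O)C(C)(C)O[Si](C)(C)C(C)(C)C | intermediate |
| 8 | ethyl (2E,4E,8R)-8-{2-[(TBS)oxy]propan-2-yl}-11-hydroxy-5-methyltrideca-2,4,12-trienoate | CCOC(=O)/C=C/C=C(\C)CC[C@H](CCC(O)C=C)C(C)(C)O[Si](C)(C)C(C)(C)C | intermediate |
| 9 | ethyl (2E,4E,8R)-8-{2-[(TBS)oxy]propan-2-yl}-5-methyl-11-oxotrideca-2,4,12-trienoate | CCOC(=O)/C=C/C=C(\C)CC[C@H](CCC(=O)C=C)C(C)(C)O[Si](C)(C)C(C)(C)C | intermediate |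
| 10 | (Z)-2-silyloxydiene (TBS dienol ether of 9), generated in situ, not isolated | C=CC(O[Si](C)(C)C(C)(C)C)=CC[C@H](C(C)(C)O[Si](C)(C)C(C)(C)C)CC/C(C)=C/C=C/C(=O)OCC | intermediate |
| 11 | ethyl (E)-3-[4,11-bis(TBS-oxy)eudesm-3-en-1β-yl]acrylate (5α-H, 10β-CH3, 7β side chain) | CC(C)(C)[Si](C)(C)OC1=CC[C@@H](/C=C/C(=O)OCC)[C@]2(C)CC[C@@H](C(C)(C)O[Si](C)(C)C(C)(C)C)C[C@@H]12 | intermediate |
| 12 | (E)-4-[4,11-bis(TBS-oxy)eudesm-3-en-1β-yl]-2-methylbut-3-en-2-ol | CC(C)(C)[Si](C)(C)OC1=CC[C@@H](/C=C/C(C)(C)O)[C@]2(C)CC[C@@H](C(C)(C)O[Si](C)(C)C(C)(C)C)C[C@@H]12 | intermediate |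
| 13 | (E)-1β-(3-hydroxy-3-methylbut-1-enyl)-11-(TBS-oxy)eudesman-4-one (5α-H, 10β-CH3, 7β) | O=C1CC[C@@H](/C=C/C(C)(C)O)[C@]2(C)CC[C@@H](C(C)(C)O[Si](C)(C)C(C)(C)C)C[C@@H]12 | intermediate |
| 14 | phloroglucinol | Oc1cc(O)cc(O)c1 | starting material |
| 15 | 11-(TBS-oxy)-1β-[1-(2,4,6-trihydroxyphenyl)-3-methylbut-2-en-1-yl]eudesman-4-one, benzylic centre as in target | O=C1CC[C@@H]([C@H](C=C(C)C)c2c(O)cc(O)cc2O)[C@]2(C)CC[C@@H](C(C)(C)O[Si](C)(C)C(C)(C)C)C[C@@H]12 | intermediate |
| 16 | 11-(TBS-oxy)-1β-[1-(2,4,6-trihydroxyphenyl)-3-methylbutyl]eudesman-4-one | O=C1CC[C@@H]([C@H](CC(C)C)c2c(O)cc(O)cc2O)[C@]2(C)CC[C@@H](C(C)(C)O[Si](C)(C)C(C)(C)C)C[C@@H]12 | intermediate |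
| 17 | 11-O-TBS 4(15)-ene, 2,4,6-trihydroxyphenyl compound | C=C1CC[C@@H]([C@H](CC(C)C)c2c(O)cc(O)cc2O)[C@]2(C)CC[C@@H](C(C)(C)O[Si](C)(C)C(C)(C)C)C[C@@H]12 | intermediate |
| 18 | 11-O-TBS macrocarpal H | C=C1CC[C@@H]([C@H](CC(C)C)c2c(O)c(C=O)c(O)c(C=O)c2O)[C@]2(C)CC[C@@H](C(C)(C)O[Si](C)(C)C(C)(C)C)C[C@@H]12 | intermediate |
| 19 | macrocarpal H | C=C1CC[C@@H]([C@H](CC(C)C)c2c(O)c(C=O)c(O)c(C=O)c2O)[C@]2(C)CC[C@@H](C(C)(C)O)C[C@@H]12 | target |

**Total steps:** 15. **Longest linear sequence:** 15.

**Three steps most likely to fail**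
1. **Step 8 (IMDA).** The quaternary-centre-forming cyclisation may be slow, or give C10 or cis-fusion diastereomers; the C5 cis isomer is fixed by Step 10, but the C10 epimer is not.
   Fallback: abandon the IMDA and build the decalin by Robinson annulation of commercial (+)-dihydrocarvone with ethyl vinyl ketone. Set the trans fusion by Li/NH3 reduction of the enone, then introduce the C1 and C4 functionality through the 1,4-dien-3-one.
2. **Step 11 (Friedel–Crafts allylation).** Attack may occur at the tertiary terminus instead, or give a poor benzylic diastereomer ratio.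
   Fallback: use an aromatic Claisen instead. Make the tertiary-allylic aryl ether of 3,5-bis(benzyloxy)phenol from the tertiary propargylic chloride, then Lindlar reduction. Rearrange thermally through a chair transition state so the C1 configuration controls the benzylic centre. Final hydrogenolysis then removes the benzyl groups and reduces the alkene together.
3. **Step 14 (Vilsmeier).** The exocyclic alkene or tertiary silyl ether may not survive POCl3/DMF, or the formylation may be incomplete.
   Fallback: change the formylation mechanism to magnesium-phenoxide ortho-formylation (MgCl2, Et3N, paraformaldehyde, MeCN, 80 °C), which is non-acidic and leaves the 1,1-disubstituted alkene and tertiary silyl ether untouched.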